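The flavanone is cut back to its flavan, and ring C is then taken apart across O1–C2 and C3–C4. Atoms O1, C8a, C4a and C4 become the 1-oxadiene of an ortho-quinone methide obtained by dearomatising ring A, while C2, C3 and ring B are 3,4-dimethoxystyrene. One chiral-acid-catalysed oxa-[4+2] cycloaddition should therefore form both bonds, close ring C and set C2. The precursor is a fully substituted 2-hydroxybenzyl alcohol whose future 8-oxygen is masked as a benzyl ether. The C4 carbonyl is introduced afterwards by benzylic oxidation, so C2 cannot racemise through a chalcone at the cycloaddition stage, and hydrogenolysis ends the route.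

Key step: step 6

Structure check: the target is (2S)-8-hydroxy-5,6,7,3',4'-pentamethoxyflavanone. The benzyl alcohol precursor, the styrene and the (S)-flavan are consistent with it and needed no correction. C2 keeps the descriptor S on C4 oxidation because the ranking O1 > C1' > C3 > H does not change.

Assumption: the sense of induction of the phosphoramide cannot be predicted with confidence. The catalyst antipode that gives the (S)-flavan is to be used; both antipodes are available.

Step 1
Reactants: 1 3,4,5-trimethoxyphenol
Product: 2 2-hydroxy-4,5,6-trimethoxybenzaldehyde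
Conditions: MgCl2, Et3N, (CH2O)n, MeCN, reflux; aq. HCl work-up
Reagents that add atoms: paraformaldehyde (formaldehyde), C=O
Why: Magnesium-phenoxide-directed ortho-formylation (Casnati–Skattebøl reaction) delivers formaldehyde to a carbon ortho to the phenoxide, and since both ortho positions of 1 are equivalent and the para position is blocked only one aldehyde can form.

Step 2
Reactants: 2 2-hydroxy-4,5,6-trimethoxybenzaldehyde
Product: 3 3,4,5-trimethoxybenzene-1,2-diol
Conditions: 30% H2O2, NaOH, THF/H2O, 0 °C → rt, Ar; then aq. HCl/Na2S2O4
Reagents that add atoms: hydrogen peroxide, OO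
Why: Dakin oxidation, in which hydroperoxide adds to the formyl group of the ortho-hydroxybenzaldehyde, the electron-rich aryl group migrates to oxygen and the aryl formate is hydrolysed in situ, the air-sensitive catechol being kept under argon and acidified promptly.

Step 3
Reactants: 3 3,4,5-trimethoxybenzene-1,2-diol
Product: 4 2,3-dihydroxy-4,5,6-trimethoxybenzaldehyde
Conditions: POCl3, DMF, 0 → 60 °C, Ar; then aq. NaOAc, 60 °C
Reagents that add atoms: N,N-dimethylformamide, CN(C)C=O; water, O
Why: Vilsmeier–Haack formylation, in which the chloroiminium ion substitutes the single unsubstituted carbon of this penta-oxygenated ring (ortho to a hydroxyl, para to a methoxy group), as in the formylation of free pyrogallol, and the warm acetate hydrolysis releases the aldehyde and any O-formylated hydroxyl.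

Step 4
Reactants: 4 2,3-dihydroxy-4,5,6-trimethoxybenzaldehyde; 5 benzyl bromide
Product: 6 3-benzyloxy-2-hydroxy-4,5,6-trimethoxybenzaldehyde
Conditions: NaH (2.2 equiv), DMSO/THF, rt; then 5 (1.0 equiv), rt; aq. NH4Cl
Reagents that add atoms: benzyl bromide (compound 5), BrCc1ccccc1
Why: Williamson etherification of the dianion, in which the C2 phenoxide is tied up by conjugation and chelation with the formyl group so that the more nucleophilic C3 phenoxide takes the single equivalent of benzyl bromide, as in the known 3-O-alkylation of 2,3-dihydroxybenzaldehyde.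

Step 5
Reactants: 6 3-benzyloxy-2-hydroxy-4,5,6-trimethoxybenzaldehyde
Product: 7 2-benzyloxy-6-(hydroxymethyl)-3,4,5-trimethoxyphenol
Conditions: NaBH4, THF/MeOH, 0 °C; pH 7 buffer work-up; used without chromatography
Reagents that add atoms: none
Why: Borohydride reduction of the aldehyde to the primary benzylic alcohol, run cold and worked up at neutral pH so that the electron-rich salicyl alcohol is neither over-reduced nor lost through its quinone methide.

Step 6
Reactants: 7 2-benzyloxy-6-(hydroxymethyl)-3,4,5-trimethoxyphenol; 8 3,4-dimethoxystyrene
Product: 10 (S)-8-benzyloxy-5,6,7,3',4'-pentamethoxyflavan [(2S)-8-benzyloxy-2-(3,4-dimethoxyphenyl)-5,6,7-trimethoxychromane], via ortho-quinone methide 9 (not isolated)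
Conditions: 3,3'-bis(2,4,6-triisopropylphenyl)-1,1'-binaphthyl-2,2'-diyl N-triflylphosphoramide (10 mol %, the enantiomer that delivers the (S)-flavan), 8 (3 equiv), 5 Å MS, toluene, −40 °C, slow addition of 7; Et3N quench at −40 °C
Reagents that add atoms: none
Why: Proposed new method: the phosphoramide should protonate the benzylic hydroxyl of 7 so that water leaves and ortho-quinone methide 9 is held at its O1 carbonyl by the chiral acid (a contact ion pair of the 2-hydroxybenzyl cation and the chiral anion); the terminal CH2 of 8 then attacks the methide carbon (C3–C4) while the phenolic oxygen collapses on the developing veratryl cation (O1–C2) in one asynchronous, inverse-electron-demand oxa-[4+2] event that restores aromatic ring A. The closest known reaction type is the chiral Brønsted acid-catalysed [4+2] cycloaddition of styrenes with ortho-quinone methides released from 2-hydroxybenzyl alcohols that carry an aryl group on the carbinol carbon; a methide carbon without a substituent, with face selection on the styrene alone, has not been shown. Ring C is closed in the [4+2] mode, the 4π oxadiene O1=C8a–C4a=C4 combining suprafacially with the 2π vinyl group to give the six-membered ring. C2 is the only new stereocentre and is under catalyst control: the anion bound at O1 sits beside the forming O1–C2 bond and its 3,3'-aryl walls should leave one enantioface of the styrene open. Regioselectivity (2-aryl, not 3-aryl) is secured by polarity, since the nucleophilic styrene CH2 bonds to the electrophilic C4 and the positive charge develops at the veratryl-stabilised C2. Chemoselectivity over styrene oligomerisation, self-addition of 9 and ionisation of the product at C2 is sought through the low temperature, the excess of 8, the slow addition, the cold basic quench and the fact that every ring carbon of 7 is substituted.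

Step 7
Reactants: 10 (S)-8-benzyloxy-5,6,7,3',4'-pentamethoxyflavan
Product: 12 (S)-8-benzyloxy-5,6,7,3',4'-pentamethoxyflavanone [(2S)-8-benzyloxy-2-(3,4-dimethoxyphenyl)-5,6,7-trimethoxychroman-4-one], via flavan-4-ol 11 (not isolated)
Conditions: DDQ (2.3 equiv), CH2Cl2/aq. pH 7 phosphate buffer, 0 °C → rt
Reagents that add atoms: water, O
Why: DDQ benzylic oxidation in wet solvent, in which hydride abstraction from C4 (on the more electron-rich ring A, the cation being stabilised by O1 and the 5- and 7-methoxy groups) is followed by water capture to 11 and a second hydride abstraction from the carbinol C–H to the aryl ketone, while C2 is not touched and keeps its configuration.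

Step 8
Reactants: 12 (S)-8-benzyloxy-5,6,7,3',4'-pentamethoxyflavanone
Product: 13 (S)-8-hydroxy-5,6,7,3',4'-pentamethoxyflavanone [(2S)-2-(3,4-dimethoxyphenyl)-8-hydroxy-5,6,7-trimethoxychroman-4-one], CNP0179923.1
Conditions: H2 (1 atm), Pd/C, EtOAc, rt
Reagents that add atoms: none
Why: Hydrogenolysis of the benzyl aryl ether over Pd/C, which should be much faster than reduction of the electron-rich aryl ketone or of the ring C–O bond, in a neutral medium that gives no opening to the chalcone, so C2 stays (S).

Compound list
1 | 3,4,5-trimethoxyphenol | COc1cc(O)cc(OC)c1OC | starting material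
2 | 2-hydroxy-4,5,6-trimethoxybenzaldehyde | COc1cc(O)c(C=O)c(OC)c1OC | intermediate
3 | 3,4,5-trimethoxybenzene-1,2-diol | COc1cc(O)c(O)c(OC)c1OC | intermediate
4 | 2,3-dihydroxy-4,5,6-trimethoxybenzaldehyde | COc1c(O)c(O)c(C=O)c(OC)c1OC | intermediate
5 | benzyl bromide | BrCc1ccccc1 | starting material
6 | 3-benzyloxy-2-hydroxy-4,5,6-trimethoxybenzaldehyde | COc1c(OCc2ccccc2)c(O)c(C=O)c(OC)c1OC | intermediate
7 | 2-benzyloxy-6-(hydroxymethyl)-3,4,5-trimethoxyphenol | OCc1c(O)c(OCc2ccccc2)c(OC)c(OC)c1OC | intermediate
8 | 3,4-dimethoxystyrene | C=Cc1ccc(OC)c(OC)c1 | starting material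
9 | 2-benzyloxy-3,4,5-trimethoxy-6-methylidenecyclohexa-2,4-dien-1-one (ortho-quinone methide, not isolated) | C=C1C(=O)C(OCc2ccccc2)=C(OC)C(OC)=C1OC | intermediate
10 | (S)-8-benzyloxy-5,6,7,3',4'-pentamethoxyflavan | COc1ccc([C@@H]2CCc3c(c(OCc4ccccc4)c(OC)c(OC)c3OC)O2)cc1OC | intermediate
11 | (2S)-8-benzyloxy-5,6,7,3',4'-pentamethoxyflavan-4-ol (both C4 epimers, not isolated) | COc1ccc([C@@H]2CC(O)c3c(c(OCc4ccccc4)c(OC)c(OC)c3OC)O2)cc1OC | intermediate
12 | (S)-8-benzyloxy-5,6,7,3',4'-pentamethoxyflavanone | COc1ccc([C@@H]2CC(=O)c3c(c(OCc4ccccc4)c(OC)c(OC)c3OC)O2)cc1OC | intermediate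
13 | (S)-8-hydroxy-5,6,7,3',4'-pentamethoxyflavanone | COc1ccc([C@@H]2CC(=O)c3c(c(O)c(OC)c(OC)c3OC)O2)cc1OC | target

Total step count: 8. Longest linear sequence: 8 steps (1 → 13; 5 and 8 are purchased).

Steps most likely to fail

Step 6. Enantioface discrimination on the styrene may be poor, because the methide carbon carries no substituent to orient the partners in the chiral pocket. Acid-initiated oligomerisation of the styrene may also outrun the cycloaddition. The fallback uses known chemistry only, sets out from 6 and rejoins the route at 12, bypassing steps 5 to 7. MeMgBr (excess, THF, 0 °C) should add to the aldehyde to give 1-(3-benzyloxy-2-hydroxy-4,5,6-trimethoxyphenyl)ethanol F1. MnO2 (CH2Cl2, rt) should oxidise this to 1-(3-benzyloxy-2-hydroxy-4,5,6-trimethoxyphenyl)ethanone F2. Me2NCH(OMe)2 (toluene, 100 °C) should convert F2 into the enaminone (E)-1-(3-benzyloxy-2-hydroxy-4,5,6-trimethoxyphenyl)-3-(dimethylamino)prop-2-en-1-one F3. Aqueous HCl in CH2Cl2 should close F3, with loss of dimethylamine, to 8-benzyloxy-5,6,7-trimethoxychromone F4. Asymmetric conjugate addition of 3,4-dimethoxyphenylboronic acid to F4 should then give 12; the conditions are Pd(OCOCF3)2, t-BuPyOx (the enantiomer that gives the 2S product), NH4PF6, H2O, ClCH2CH2Cl, 60 °C. This is an established entry to enantioenriched flavanones. Step 8 follows unchanged.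

Step 7. Hydride loss from C2 (an oxygen-bearing 3,4-dimethoxybenzylic position) may compete with C4. The C4 cation may also eliminate to the flav-3-ene, which is oxidised on to the flavylium ion. Either channel erases the C2 stereocentre, and excess quinone may in addition dehydrogenate 12 to the flavone. The fallback sets out from 10 and rejoins at 12. Pb(OAc)4 (benzene, rt to 50 °C) should acetoxylate C4, the classical flavan to 4-acetoxyflavan oxidation, to give (2S)-8-benzyloxy-5,6,7,3',4'-pentamethoxyflavan-4-yl acetate F5. LiOH (THF/H2O) should free flavan-4-ol 11, which is isolated in this variant. MnO2 or Dess–Martin periodinane buffered with NaHCO3 should oxidise 11 to 12. No quinone is present at any stage, so onward dehydrogenation is not possible.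

Step 3. O-Formylation or O-phosphorylation and air oxidation of the unprotected catechol may displace clean C-formylation; the same flanking groups may also erode the hydroxyl discrimination of step 4. The fallback sets out from 3 and rejoins at 6, bypassing step 4 as well. Exhaustive benzylation (5, K2CO3, DMF, rt) should give 1,2-bis(benzyloxy)-3,4,5-trimethoxybenzene F6. Vilsmeier–Haack formylation (POCl3, DMF, 70 °C) at the only free carbon of this penta-alkoxybenzene should give 2,3-bis(benzyloxy)-4,5,6-trimethoxybenzaldehyde F7. MgBr2·OEt2 (toluene/Et2O, reflux) should remove selectively the benzyl ether ortho to the formyl group through a magnesium chelate, releasing benzyl bromide and giving 6. The benzyl group is cleaved by bromide far more readily than the ortho methyl ether.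

Further compounds
F1 | step 6 | 1-(3-benzyloxy-2-hydroxy-4,5,6-trimethoxyphenyl)ethanol (racemic) | CC(O)c1c(O)c(OCc2ccccc2)c(OC)c(OC)c1OC
F2 | step 6 | 1-(3-benzyloxy-2-hydroxy-4,5,6-trimethoxyphenyl)ethanone | CC(=O)c1c(O)c(OCc2ccccc2)c(OC)c(OC)c1OC
F3 | step 6 | (E)-1-(3-benzyloxy-2-hydroxy-4,5,6-trimethoxyphenyl)-3-(dimethylamino)prop-2-en-1-one | CN(C)/C=C/C(=O)c1c(O)c(OCc2ccccc2)c(OC)c(OC)c1OC
F4 | step 6 | 8-benzyloxy-5,6,7-trimethoxychromone | O=c1ccoc2c(OCc3ccccc3)c(OC)c(OC)c(OC)c12
F5 | step 7 | (2S)-8-benzyloxy-5,6,7,3',4'-pentamethoxyflavan-4-yl acetate (C4 epimers) | COc1ccc([C@@H]2CC(OC(C)=O)c3c(c(OCc4ccccc4)c(OC)c(OC)c3OC)O2)cc1OC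
F6 | step 3 | 1,2-bis(benzyloxy)-3,4,5-trimethoxybenzene | COc1cc(OCc2ccccc2)c(OCc2ccccc2)c(OC)c1OC
F7 | step 3 | 2,3-bis(benzyloxy)-4,5,6-trimethoxybenzaldehyde | COc1c(C=O)c(OCc2ccccc2)c(OCc2ccccc2)c(OC)c1OC
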